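## Retrosynthetic overview

1. The target is traced back to a C3 ketone/C4 hydroxymethyl compound (CH2OH → CH3 via the iodide), itself unmasked from a 2-isoxazoline fused on ring A; the aryl ether comes from a Mitsunobu reaction of the C11 alcohol with umbelliferone.
2. The C9–CH2OH unit (H9 α) comes from 9-BBN hydroboration of a 7,9(11)-diene, made by Wittig methylenation of the C9 enone, which is carvone's own enone.
3. Key step: ring A is closed by an intramolecular nitrile oxide–alkene [3+2] cycloaddition (C3–C4 bond) between a C10-tethered nitrile oxide and carvone's isopropenyl group, giving the trans-decalin.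
4. The C10 quaternary centre comes from methylation, then propargylation of (R)-(−)-carvone anti to the isopropenyl group; the alkyne is hydrated to the aldehyde that becomes the oxime.
5. Ring order: ring B is bought in (R)-carvone (C5 stereocentre) → ring A plus isoxazoline by cycloaddition → coumarin bought as umbelliferone.

Assumption: the target is taken as drawn, (5R,9S,10S) in drimane numbering (H5 α, CH3-10 β, CH2OAr-9 β); drimane numbering and α/β face labels are used for all bicyclic compounds (α = face opposite the C10 methyl).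

## Route

Step 1
Reactants: 1 (R)-(−)-carvone
Product: 3 (5R,6RS)-2,6-dimethyl-5-(prop-1-en-2-yl)cyclohex-2-en-1-one (6-methylcarvone; C6 epimer mixture), via lithium dienolate 2 (not isolated)
Conditions: LiN(iPr)2 (1.1 equiv), THF, −78 °C; MeI, −78 → 0 °C
Reagents that add atoms: iodomethane, CI
Why: Kinetic α'-deprotonation gives the cross-conjugated lithium dienolate, and enolate alkylation with MeI installs the future C10 methyl; the C6 epimer ratio is irrelevant because this centre is re-enolised in step 2.

Step 2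
Reactants: 3 6-methylcarvone
Product: 5 (5S,6S)-2,6-dimethyl-5-(prop-1-en-2-yl)-6-(prop-2-yn-1-yl)cyclohex-2-en-1-one (propargyl trans to isopropenyl), via lithium dienolate 4 (not isolated)
Conditions: LiN(iPr)2 (1.2 equiv), THF, −78 °C; propargyl bromide, −78 → 0 °C
Reagents that add atoms: propargyl bromide (3-bromoprop-1-yne), C#CCBr
Why: Enolate alkylation in which the electrophile approaches the face opposite the adjacent C5 isopropenyl group (1,2-induction from the purchased stereocentre), so the quaternary centre (future C10) carries the three-carbon chain trans and the methyl cis to isopropenyl, as a trans-decalin requires.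

Step 3
Reactants: 5 propargyl ketone
Product: 6 3-[(1S,6S)-1,3-dimethyl-2-oxo-6-(prop-1-en-2-yl)cyclohex-3-en-1-yl]propanal
Conditions: CpRu(MeCN)3PF6 (2 mol %), 5,5'-bis(trifluoromethyl)-2,2'-bipyridine (2 mol %), NMP/H2O 4:1, 25 °C
Reagents that add atoms: water, O
Why: Ruthenium-vinylidene-mediated anti-Markovnikov alkyne hydration gives the aldehyde (future C3) under neutral conditions that leave the enone and the 1,1-disubstituted alkene untouched.

Step 4
Reactants: 6 keto aldehyde
Product: 9 tricyclic isoxazoline enone (ring A closed; 2-isoxazoline C3=N–O–CH2–C4 fused on C3–C4; 4β-CH3; 10β-CH3; 5α-H; 8-CH3; Δ7; 9-oxo), via aldoxime 7 (not isolated), via nitrile oxide 8 (not isolated)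
Conditions: 50 % aq NH2OH (1.1 equiv), EtOH, 25 °C, concentrate; aq NaOCl, CH2Cl2 (0.02 M), 0 → 25 °C
Reagents that add atoms: hydroxylamine, NO
Why: Oxime formation, oxidation to the nitrile oxide and an intramolecular Huisgen nitrile oxide–alkene [3+2] cycloaddition onto the isopropenyl group close ring A through the C3–C4 bond; tether and alkene are trans-diequatorial on ring B so the fusion is trans, and the chair-like transition state puts the O–CH2 arm equatorial (α) on C4, a centre that later becomes CMe2 so either epimer would serve.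

Step 5
Reactants: 9 isoxazoline enone
Product: 10 isoxazoline 7,9(11)-diene (as 9 but with C9=CH2 in place of C9=O)
Conditions: Ph3PCH3Br (4 equiv), KOtBu (4 equiv), toluene, 90 °C
Reagents that add atoms: methyltriphenylphosphonium bromide, C[P+](c1ccccc1)(c1ccccc1)c1ccccc1.[Br-]
Why: Wittig methylenation with excess ylide at elevated temperature converts the hindered enone, which has no α'-hydrogen, into the exocyclic diene, while the isoxazoline that masks the C3 ketone is inert to the ylide.

Step 6
Reactants: 10 isoxazoline diene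
Product: 12 isoxazoline alcohol (9β-CH2OH; 9α-H; Δ7; 8-CH3; isoxazoline on C3–C4 as in 9), via B-alkyl-9-BBN adduct 11 (not isolated)
Conditions: 9-BBN (2.5 equiv), THF, 0 → 40 °C; NaOH, H2O2, 0 °C
Reagents that add atoms: 9-borabicyclo[3.3.1]nonane (9-BBN), B1C2CCCC1CCC2 (boron and ring remain only in 11); hydrogen peroxide, OO
Why: Hydroboration–oxidation in which 9-BBN adds only to the exocyclic terminus of the diene, boron to C11 and hydrogen to C9 from the α face opposite the axial C10 methyl, setting C9 (H α, CH2OH β-equatorial); oxidation occurs with retention.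

Step 7
Reactants: 12 isoxazoline alcohol; 13 umbelliferone (7-hydroxy-2H-chromen-2-one)
Product: 14 isoxazoline aryl ether (C11–O–C7 of the coumarin; otherwise as 12)
Conditions: PPh3, DIAD, THF, 0 → 40 °C
Reagents that add atoms: none
Why: Mitsunobu etherification, in which the acidic phenol (pKa about 7.8) displaces the oxyphosphonium at the primary C11 carbon by SN2 without touching any stereocentre.

Step 8
Reactants: 14 isoxazoline aryl ether
Product: 16 7-{[(1S,4aR,5R,8aS)-5-(hydroxymethyl)-2,5,8a-trimethyl-6-oxo-1,4,4a,5,6,7,8,8a-octahydronaphthalen-1-yl]methoxy}-2H-chromen-2-one (3-oxo; 4α-CH2OH; 4β-CH3), via hydroxy imine 15 (not isolated)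
Conditions: Mo(CO)6 (1 equiv), MeCN/H2O 10:1, 80 °C
Reagents that add atoms: water, O
Why: Mo(CO)6-mediated reductive N–O cleavage of the 2-isoxazoline followed by hydrolysis of the β-hydroxy imine in the wet solvent unveils the C3 ketone and the C4 hydroxymethyl group without reducing the coumarin or the trisubstituted alkene.

Step 9
Reactants: 16 β-hydroxy ketone
Product: 17 7-{[(1S,4aR,5S,8aS)-5-(iodomethyl)-2,5,8a-trimethyl-6-oxo-1,4,4a,5,6,7,8,8a-octahydronaphthalen-1-yl]methoxy}-2H-chromen-2-one (4α-CH2I)
Conditions: I2, PPh3, imidazole, toluene, 90 °C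
Reagents that add atoms: iodine, II
Why: Garegg–Samuelsson (Appel-type) iodination, in which iodide displaces the oxyphosphonium by SN2; the neopentyl carbon needs heat, but elimination is impossible because C4 is quaternary.

Step 10
Reactants: 17 neopentyl iodide
Product: 18 7-{[(1S,4aR,8aS)-2,5,5,8a-tetramethyl-6-oxo-1,4,4a,5,6,7,8,8a-octahydronaphthalen-1-yl]methoxy}-2H-chromen-2-one (target)
Conditions: Bu3SnH (3 equiv), (PhSe)2 (10 mol %), AIBN (cat.), PhH, 80 °C
Reagents that add atoms: none
Why: Tin hydride radical-chain dehalogenation turns CH2I into the second C4 methyl, and benzeneselenol formed in situ from (PhSe)2 transfers hydrogen fast enough to outrun the 1,2-acyl shift (Dowd–Beckwith ring expansion) open to this β-keto primary radical.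

## Compound list

1 | (R)-(−)-carvone, (5R)-2-methyl-5-(prop-1-en-2-yl)cyclohex-2-en-1-one | CC1=CC[C@@H](C(C)=C)CC1=O | starting material
2 | lithium cross-conjugated dienolate of carvone (C1–OLi, C1=C6) | CC1=CC[C@@H](C(C)=C)C=C1O[Li] | intermediate
3 | (5R,6RS)-2,6-dimethyl-5-(prop-1-en-2-yl)cyclohex-2-en-1-one (6-methylcarvone, C6 epimers) | CC1=CC[C@@H](C(C)=C)C(C)C1=O | intermediate
4 | lithium dienolate of 3 (C1–OLi, C1=C6) | CC1=CC[C@@H](C(C)=C)C(C)=C1O[Li] | intermediate
5 | (5S,6S)-2,6-dimethyl-5-(prop-1-en-2-yl)-6-(prop-2-yn-1-yl)cyclohex-2-en-1-one | CC1=CC[C@@H](C(C)=C)[C@](C)(CC#C)C1=O | intermediate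
6 | 3-[(1S,6S)-1,3-dimethyl-2-oxo-6-(prop-1-en-2-yl)cyclohex-3-en-1-yl]propanal | CC1=CC[C@@H](C(C)=C)[C@](C)(CCC=O)C1=O | intermediate
7 | aldoxime of 6 (E/Z mixture) | CC1=CC[C@@H](C(C)=C)[C@](C)(CCC=NO)C1=O | intermediate
8 | nitrile oxide from 7, 3-[(1S,6S)-1,3-dimethyl-2-oxo-6-(prop-1-en-2-yl)cyclohex-3-en-1-yl]propanenitrile oxide | CC1=CC[C@@H](C(C)=C)[C@](C)(CCC#[N+][O-])C1=O | intermediate
9 | tricyclic isoxazoline enone: trans-fused ring A/ring B, 2-isoxazoline C3=N–O–CH2–C4 (CH2 α), 4β-CH3, 10β-CH3, 5α-H, 8-CH3, Δ7, 9-oxo | CC1=CC[C@H]2[C@]3(C)CON=C3CC[C@]2(C)C1=O | intermediate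
10 | isoxazoline 7,9(11)-diene (9-methylene analogue of 9) | CC1=CC[C@H]2[C@]3(C)CON=C3CC[C@]2(C)C1=C | intermediate
11 | B-alkyl-9-BBN adduct (boron on C11, 9α-H) | CC1=CC[C@H]2[C@]3(C)CON=C3CC[C@]2(C)[C@H]1CB1C2CCCC1CCC2 | intermediate
12 | isoxazoline alcohol (9β-CH2OH, 9α-H, Δ7) | CC1=CC[C@H]2[C@]3(C)CON=C3CC[C@]2(C)[C@H]1CO | intermediate
13 | umbelliferone, 7-hydroxy-2H-chromen-2-one | Oc1ccc2ccc(=O)oc2c1 | starting material
14 | isoxazoline aryl ether (C11–O–coumarin-7-yl) | CC1=CC[C@H]2[C@]3(C)CON=C3CC[C@]2(C)[C@H]1COc1ccc2ccc(=O)oc2c1 | intermediate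
15 | β-hydroxy imine (C3=NH, 4α-CH2OH) | CC1=CC[C@H]2[C@](C)(CO)C(=N)CC[C@]2(C)[C@H]1COc1ccc2ccc(=O)oc2c1 | intermediate
16 | 7-{[(1S,4aR,5R,8aS)-5-(hydroxymethyl)-2,5,8a-trimethyl-6-oxo-1,4,4a,5,6,7,8,8a-octahydronaphthalen-1-yl]methoxy}-2H-chromen-2-one | CC1=CC[C@H]2[C@](C)(CO)C(=O)CC[C@]2(C)[C@H]1COc1ccc2ccc(=O)oc2c1 | intermediate
17 | 7-{[(1S,4aR,5S,8aS)-5-(iodomethyl)-2,5,8a-trimethyl-6-oxo-1,4,4a,5,6,7,8,8a-octahydronaphthalen-1-yl]methoxy}-2H-chromen-2-one | CC1=CC[C@H]2[C@](C)(CI)C(=O)CC[C@]2(C)[C@H]1COc1ccc2ccc(=O)oc2c1 | intermediate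
18 | 7-{[(1S,4aR,8aS)-2,5,5,8a-tetramethyl-6-oxo-1,4,4a,5,6,7,8,8a-octahydronaphthalen-1-yl]methoxy}-2H-chromen-2-one (CNP0262399.5) | CC1=CC[C@H]2C(C)(C)C(=O)CC[C@]2(C)[C@H]1COc1ccc2ccc(=O)oc2c1 | target

## Step count and risks

Total step count: 10. Longest linear sequence: 10 steps (1 → 18); umbelliferone 13 enters at step 7.

The three steps most likely to fail:

Step 5 (methylenation of the hindered C9 enone). The ylide may only act as a base (γ-enolisation) or fail to reach the carbonyl flanked by the quaternary C10. The fallback sets out from 9 and swaps olefination for addition–elimination. Me3SiCH2Li premixed with anhydrous CeCl3 in THF at −78 °C adds to hindered, enolisable ketones and gives the tertiary 9β-hydroxy-9α-(trimethylsilylmethyl) carbinol F1 (either C9 epimer serves). Peterson elimination of F1 with KH in THF then expels trimethylsilanolate and returns to the route at diene 10.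

Step 7 (Mitsunobu etherification at the β-branched C11 carbinol). The betaine may be consumed unproductively, or elimination to diene 10 may compete. The fallback sets out from 12 and separates activation from displacement. MsCl and Et3N in CH2Cl2 at 0 °C give the C11 methanesulfonate F2. F2 is then heated with umbelliferone 13 and Cs2CO3 in DMF at 80 °C (Williamson etherification with a weakly basic phenoxide), returning to the route at 14.

Step 9 (SN2 iodination at the neopentyl C4–CH2OH). Displacement may be too slow, and retro-aldol loss of formaldehyde may compete on heating. The fallback sets out from 16 and avoids any substitution at that carbon. 1,1'-Thiocarbonyldiimidazole with DMAP in CH2Cl2 at 40 °C gives the O-(imidazol-1-ylthiocarbonyl) derivative F3. Barton–McCombie deoxygenation of F3 (Bu3SnH, 10 mol % (PhSe)2, AIBN, toluene, 110 °C) cleaves the C–O bond homolytically and gives the target 18 directly, bypassing iodide 17 and step 10.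

## Further compounds

F1 | step 5 | 9β-hydroxy-9α-(trimethylsilylmethyl) adduct of isoxazoline enone 9 | CC1=CC[C@H]2[C@]3(C)CON=C3CC[C@]2(C)[C@]1(O)C[Si](C)(C)C
F2 | step 7 | C11 methanesulfonate of isoxazoline alcohol 12 | CC1=CC[C@H]2[C@]3(C)CON=C3CC[C@]2(C)[C@H]1COS(C)(=O)=O
F3 | step 9 | O-(1H-imidazol-1-ylthiocarbonyl) derivative of β-hydroxy ketone 16 | CC1=CC[C@H]2[C@](C)(COC(=S)n3ccnc3)C(=O)CC[C@]2(C)[C@H]1COc1ccc2ccc(=O)oc2c1
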